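The cyclohexane ring (C5–C10) is closed last by forming C7–C8: an intramolecular allylboration in which a 2-(methoxycarbonyl)allylboronate (B–C13–C11=C7) adds through C7 to a C8 aldehyde. Numbering is that of the elemane skeleton (lactone C12(=O)–O–C6 with C11=C13 on C7; angelate on O8; C4(=C3)–C15O2H on C5; vinyl C1=C2 and C14 on C10). This one operation closes the six-membered ring, sets C7 and C8 and unveils the C11=C13 methylene, exploiting the homoallylic relation between the C8 carbinol and the C7–C11(=C13)–C12 acrylate of the α-methylene lactone. The acyclic precursor carries C5, C6 and C10, set by an enantioselective Ireland–Claisen rearrangement of an itaconate and a Felkin alkynylation.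

Key step: step 10

Assumption: the (R,R)-antipode of the diazaborolidine controller is taken to deliver the (2R,3S)-acid 9 in step 4; should the sense of induction prove opposite, the (S,S)-antipode is used and nothing else changes.

Step 1
Reactants: 1 tert-butyl(but-3-yn-1-yloxy)dimethylsilane
Product: 3 (2E)-5-[(tert-butyldimethylsilyl)oxy]-3-methylpent-2-en-1-ol, via alkenylalane 2 (not isolated)
Conditions: Me3Al, Cp2ZrCl2 (cat.), CH2Cl2, 0 → 23 °C; then (CH2O)n, THF, 0 → 23 °C; aqueous potassium sodium tartrate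
Reagents that add atoms: trimethylaluminium C[Al](C)C; paraformaldehyde (as formaldehyde) C=O
Why: Zirconium-catalysed syn-carboalumination of the terminal alkyne (Negishi carboalumination) places methyl on the internal carbon and the alkenylalane is hydroxymethylated by formaldehyde with retention, so the E-trisubstituted allylic alcohol should result with no stereocenter formed.

Step 2
Reactants: 3 (2E)-5-[(tert-butyldimethylsilyl)oxy]-3-methylpent-2-en-1-ol; 4 itaconic anhydride
Product: 5 itaconic acid 4-monoester of alcohol 3 (allyl ester on the CH2-side carboxyl; conjugated acid free)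
Conditions: toluene, 70 °C
Reagents that add atoms: none
Why: Uncatalysed alcoholysis of the cyclic anhydride (anhydride ring-opening esterification) should occur at the more electrophilic non-conjugated carbonyl, which puts the allyl ester on the future C6 carboxyl and leaves the conjugated C15 acid free.

Step 3
Reactants: 5 itaconic acid 4-monoester
Product: 6 1-tert-butyl 4-[(2E)-5-(silyloxy)-3-methylpent-2-enyl] 2-methylidenebutanedioate
Conditions: O-tert-butyl-N,N′-diisopropylisourea, CH2Cl2, 23 °C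
Reagents that add atoms: O-tert-butyl-N,N′-diisopropylisourea CC(C)NC(=NC(C)C)OC(C)(C)C
Why: Esterification of the acid by the O-alkylisourea (isourea alkylation) runs under neutral conditions, so the silyl ether survives and the itaconate is not isomerised into conjugation.

Step 4
Reactants: 6 mixed itaconate diester
Product: 9 (2R,3S)-2-(3-tert-butoxy-3-oxoprop-1-en-2-yl)-3-[2-(tert-butyldimethylsilyloxy)ethyl]-3-methylpent-4-enoic acid, via boron ketene acetal 7 (not isolated), via acyloxyborane 8 (not isolated)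
Conditions: (R,R)-N,N′-ditosyl-1,2-diphenylethane-1,2-diamine, BBr3, CH2Cl2, 23 °C, then vacuum (gives the 2-bromodiazaborolidine); 6, Et3N, toluene/hexane, −78 °C, then −20 → 4 °C; aqueous work-up
Reagents that add atoms: none
Why: In this enantioselective boron-mediated Ireland–Claisen rearrangement, soft enolisation at the doubly activated C5–H should give the dienolate with the acrylate carbon trans to O–B, and its chair [3,3] shift with the E-olefin (C9 chain equatorial, C14 methyl axial) forms C5–C10 and sets C5 and the quaternary C10 in the required relative sense, while the C2-symmetric sulfonamide controller selects the face.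

Step 5
Reactants: 9 (2R,3S)-acid
Product: 11 tert-butyl (3R,4S)-4-[2-(tert-butyldimethylsilyloxy)ethyl]-3-formyl-4-methyl-2-methylidenehex-5-enoate, via acid chloride 10 (not isolated)
Conditions: 1-chloro-N,N,2-trimethylprop-1-en-1-amine, CH2Cl2, 0 °C; then LiAlH(Ot-Bu)3, THF, −78 °C
Reagents that add atoms: none
Why: The neutral α-chloroenamine makes the acid chloride without acid or base that could epimerise C5, and LiAlH(Ot-Bu)3 at −78 °C reduces an acid chloride only as far as the aldehyde (partial hydride reduction) while both esters are left alone.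

Step 6
Reactants: 11 aldehyde; 12 methyl propiolate
Product: 14 1-tert-butyl 7-methyl (3R,4R)-4-hydroxy-2-methylidene-3-[(3S)-5-(silyloxy)-3-methylpent-1-en-3-yl]hept-5-ynedioate, via lithium acetylide 13 (not isolated)
Conditions: 12, LiN(SiMe3)2, THF, −78 °C; then 11, −78 °C; aq. NH4Cl at −78 °C
Reagents that add atoms: none
Why: 1,2-Addition of the lithium acetylide to the aldehyde (alkynylation) under Felkin–Anh control, with the quaternary C10 group as the large substituent anti to the nucleophile and the acrylate as the medium one, should give the (R)-carbinol at C6.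

Step 7
Reactants: 14 γ-hydroxy ynoate
Product: 15 (3R,4R)-4-(tert-butyldimethylsilyloxy) ynoate
Conditions: t-BuMe2SiOTf, 2,6-lutidine, CH2Cl2, −78 → 0 °C
Reagents that add atoms: tert-butyldimethylsilyl trifluoromethanesulfonate CC(C)(C)[Si](C)(C)OS(=O)(=O)C(F)(F)F
Why: Silylation of the hindered propargylic alcohol with the silyl triflate and a non-nucleophilic base (silyl ether formation) blocks O6 so that it cannot lactonise onto C12 once the cis-enoate is made.

Step 8
Reactants: 15 silylated ynoate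
Product: 17 1-tert-butyl 7-methyl (3R,4S,5Z)-4-(silyloxy)-2-methylidene-6-[(pinacolboryl)methyl]-3-[(3S)-5-(silyloxy)-3-methylpent-1-en-3-yl]hept-5-enedioate, via vinylalane 16 (not isolated)
Conditions: i-Bu2AlH, HMPA, THF, 0 °C; then ICH2Bpin, 0 → 23 °C
Reagents that add atoms: 2-(iodomethyl)-4,4,5,5-tetramethyl-1,3,2-dioxaborolane ICB1OC(C)(C)C(C)(C)O1
Why: Conjugate syn-hydroalumination of the ynoate by the i-Bu2AlH–HMPA complex (the α-substituted acrylate is expected to need copper catalysis to react) gives the α-alumino enoate with H7 and aluminium cis, and transfer of this alkenyl group to the (iodomethyl)boronate with 1,2-shift and loss of iodide (Matteson-type homologation) fixes the 5Z geometry with C6 cis to the ester.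

Step 9
Reactants: 17 allylboronate bis-silyl ether
Product: 18 (3R,4S,5Z)-allylboronate with free primary alcohol at C8
Conditions: camphorsulfonic acid (cat.), MeOH/CH2Cl2, 0 °C
Reagents that add atoms: none
Why: Acid-catalysed methanolysis cleaves the unhindered primary silyl ether much faster than the secondary one flanked by C5 and C7 (selective desilylation), and the pinacol boronate tolerates these conditions.

Step 10
Reactants: 18 allylboronate alcohol
Product: 21 tert-butyl 2-[(1R,2S,4S,5R,6R)-6-(tert-butyldimethylsilyloxy)-2-ethenyl-4-hydroxy-5-(3-methoxy-3-oxoprop-1-en-2-yl)-2-methylcyclohexyl]prop-2-enoate, via aldehyde 19 (not isolated), via borate ester 20 (not isolated)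
Conditions: Dess–Martin periodinane, CH2Cl2, 0 → 23 °C; filtration, then toluene, 50 °C; pH 7 buffer
Reagents that add atoms: none
Why: The aldehyde released at C8 is attacked by C7 of the allylboronate through a closed six-membered Zimmerman–Traxler transition state (B–O8 coordination, C13–B bond broken, C11=C13 formed), which is the known allylboration of aldehydes by 2-alkoxycarbonyl allylboronates run intramolecularly. The carbocycle C5–C10 closes in a 6-exo-trig mode at the aldehyde carbon, and the two chairs (boracycle and forming cyclohexane) are fused like a trans-decalin. C7 and C8 are set relative to each other by the 5Z olefin geometry: C6 is trans to the CH2B carbon and so sits equatorial in the boracycle, which places H7 and H8 anti and gives the trans C11/O8 relationship. Their sense relative to C5, C6 and C10 is set by the forming cyclohexane chair, which keeps the C5 acrylate, the C6 silyl ether and O8 equatorial and only the C14 methyl axial, whereas the flipped chair would put the C5, C6 and vinyl substituents axial. The step needs chemoselectivity (only the aldehyde reacts; both acrylates and the vinyl group are inert to the boronate) and must stop before the O8 borate attacks the C12 ester, which the mild temperature and the strain of that trans-fused lactone should secure.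

Step 11
Reactants: 21 cyclohexanol; 22 angelic acid
Product: 24 8-O-angelate of 21, via mixed anhydride 23 (not isolated)
Conditions: 22, 2,4,6-trichlorobenzoyl chloride, Et3N, toluene, 23 °C; then 21, 75 °C
Reagents that add atoms: none
Why: Yamaguchi esterification of the equatorial C8 alcohol by the preformed mixed anhydride, run without a nucleophilic pyridine catalyst, should give the angelate without Z to E isomerisation to the tiglate and faster than O8 can lactonise onto C12.

Step 12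
Reactants: 24 angelate silyl ether
Product: 26 tert-butyl ester of the target (6,12-lactone closed), via hydroxy ester 25 (not isolated)
Conditions: HF·pyridine, THF, 0 → 40 °C
Reagents that add atoms: none
Why: Desilylation by HF frees the equatorial 6-OH, which lies trans-diequatorial to the C7 acrylate and closes the trans-fused γ-lactone onto the C12 methyl ester by acid-promoted transesterification (lactonisation), the tert-butyl ester at C15 being inert to acyl substitution.

Step 13
Reactants: 26 lactone tert-butyl ester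
Product: 27 CNP0256928.3
Conditions: CF3CO2H, CH2Cl2, 0 → 23 °C
Reagents that add atoms: none
Why: Acidolysis of the tert-butyl ester through the tert-butyl cation (loss of isobutene) frees the C15 acid without touching the lactone, the angelate or the three alkenes.

Compound list

1 | tert-butyl(but-3-yn-1-yloxy)dimethylsilane | C#CCCO[Si](C)(C)C(C)(C)C | starting material
2 | [(1E)-4-{[tert-butyl(dimethyl)silyl]oxy}-2-methylbut-1-en-1-yl]dimethylalumane | C[Al](C)/C=C(\C)CCO[Si](C)(C)C(C)(C)C | intermediate (not isolated)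
3 | (2E)-5-{[tert-butyl(dimethyl)silyl]oxy}-3-methylpent-2-en-1-ol | OC/C=C(\C)CCO[Si](C)(C)C(C)(C)C | intermediate
4 | itaconic anhydride (3-methylideneoxolane-2,5-dione) | C=C1CC(=O)OC1=O | starting material
5 | 4-{[(2E)-5-{[tert-butyl(dimethyl)silyl]oxy}-3-methylpent-2-en-1-yl]oxy}-2-methylidene-4-oxobutanoic acid | C=C(CC(=O)OC/C=C(\C)CCO[Si](C)(C)C(C)(C)C)C(=O)O | intermediate
6 | 1-tert-butyl 4-[(2E)-5-{[tert-butyl(dimethyl)silyl]oxy}-3-methylpent-2-en-1-yl] 2-methylidenebutanedioate | C=C(CC(=O)OC/C=C(\C)CCO[Si](C)(C)C(C)(C)C)C(=O)OC(C)(C)C | intermediate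
7 | tert-butyl (3Z)-4-{[(4R,5R)-1,3-bis(4-methylbenzenesulfonyl)-4,5-diphenyl-1,3,2-diazaborolidin-2-yl]oxy}-4-{[(2E)-5-{[tert-butyl(dimethyl)silyl]oxy}-3-methylpent-2-en-1-yl]oxy}-2-methylidenebut-3-enoate | C=C(/C=C(\OC/C=C(\C)CCO[Si](C)(C)C(C)(C)C)OB1N(S(=O)(=O)c2ccc(C)cc2)[C@H](c2ccccc2)[C@@H](c2ccccc2)N1S(=O)(=O)c1ccc(C)cc1)C(=O)OC(C)(C)C | intermediate (not isolated)
8 | (4R,5R)-1,3-bis(4-methylbenzenesulfonyl)-4,5-diphenyl-1,3,2-diazaborolidin-2-yl (2R,3S)-2-(3-tert-butoxy-3-oxoprop-1-en-2-yl)-3-(2-{[tert-butyl(dimethyl)silyl]oxy}ethyl)-3-methylpent-4-enoate | C=C[C@](C)(CCO[Si](C)(C)C(C)(C)C)[C@H](C(=C)C(=O)OC(C)(C)C)C(=O)OB1N(S(=O)(=O)c2ccc(C)cc2)[C@H](c2ccccc2)[C@@H](c2ccccc2)N1S(=O)(=O)c1ccc(C)cc1 | intermediate (not isolated)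
9 | (2R,3S)-2-(3-tert-butoxy-3-oxoprop-1-en-2-yl)-3-(2-{[tert-butyl(dimethyl)silyl]oxy}ethyl)-3-methylpent-4-enoic acid | C=C[C@](C)(CCO[Si](C)(C)C(C)(C)C)[C@H](C(=C)C(=O)OC(C)(C)C)C(=O)O | intermediate
10 | tert-butyl (3R,4S)-4-(2-{[tert-butyl(dimethyl)silyl]oxy}ethyl)-3-(carbonochloridoyl)-4-methyl-2-methylidenehex-5-enoate | C=C[C@](C)(CCO[Si](C)(C)C(C)(C)C)[C@H](C(=C)C(=O)OC(C)(C)C)C(Cl)=O | intermediate (not isolated)
11 | tert-butyl (3R,4S)-4-(2-{[tert-butyl(dimethyl)silyl]oxy}ethyl)-3-formyl-4-methyl-2-methylidenehex-5-enoate | C=C[C@](C)(CCO[Si](C)(C)C(C)(C)C)[C@H](C(=C)C(=O)OC(C)(C)C)C=O | intermediate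
12 | methyl propiolate (methyl prop-2-ynoate) | C#CC(=O)OC | starting material
13 | methyl 3-lithioprop-2-ynoate | [Li]C#CC(=O)OC | intermediate (not isolated)
14 | 1-tert-butyl 7-methyl (3R,4R)-3-[(3S)-5-{[tert-butyl(dimethyl)silyl]oxy}-3-methylpent-1-en-3-yl]-4-hydroxy-2-methylidenehept-5-ynedioate | C=C[C@](C)(CCO[Si](C)(C)C(C)(C)C)[C@H](C(=C)C(=O)OC(C)(C)C)[C@@H](O)C#CC(=O)OC | intermediate
15 | 1-tert-butyl 7-methyl (3R,4R)-4-{[tert-butyl(dimethyl)silyl]oxy}-3-[(3S)-5-{[tert-butyl(dimethyl)silyl]oxy}-3-methylpent-1-en-3-yl]-2-methylidenehept-5-ynedioate | C=C[C@](C)(CCO[Si](C)(C)C(C)(C)C)[C@H](C(=C)C(=O)OC(C)(C)C)[C@@H](O[Si](C)(C)C(C)(C)C)C#CC(=O)OC | intermediate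
16 | 1-tert-butyl 7-methyl (3R,4R,5E)-6-[bis(2-methylpropyl)alumanyl]-4-{[tert-butyl(dimethyl)silyl]oxy}-3-[(3S)-5-{[tert-butyl(dimethyl)silyl]oxy}-3-methylpent-1-en-3-yl]-2-methylidenehept-5-enedioate | C=C[C@](C)(CCO[Si](C)(C)C(C)(C)C)[C@H](C(=C)C(=O)OC(C)(C)C)[C@@H](O[Si](C)(C)C(C)(C)C)/C=C(/[Al](CC(C)C)CC(C)C)C(=O)OC | intermediate (not isolated)
17 | 1-tert-butyl 7-methyl (3R,4S,5Z)-4-{[tert-butyl(dimethyl)silyl]oxy}-3-[(3S)-5-{[tert-butyl(dimethyl)silyl]oxy}-3-methylpent-1-en-3-yl]-2-methylidene-6-[(4,4,5,5-tetramethyl-1,3,2-dioxaborolan-2-yl)methyl]hept-5-enedioate | C=C[C@](C)(CCO[Si](C)(C)C(C)(C)C)[C@H](C(=C)C(=O)OC(C)(C)C)[C@@H](O[Si](C)(C)C(C)(C)C)/C=C(/CB1OC(C)(C)C(C)(C)O1)C(=O)OC | intermediate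
18 | 1-tert-butyl 7-methyl (3R,4S,5Z)-4-{[tert-butyl(dimethyl)silyl]oxy}-3-[(3S)-5-hydroxy-3-methylpent-1-en-3-yl]-2-methylidene-6-[(4,4,5,5-tetramethyl-1,3,2-dioxaborolan-2-yl)methyl]hept-5-enedioate | C=C[C@](C)(CCO)[C@H](C(=C)C(=O)OC(C)(C)C)[C@@H](O[Si](C)(C)C(C)(C)C)/C=C(/CB1OC(C)(C)C(C)(C)O1)C(=O)OC | intermediate
19 | 1-tert-butyl 7-methyl (3R,4S,5Z)-4-{[tert-butyl(dimethyl)silyl]oxy}-3-[(3S)-3-methyl-5-oxopent-1-en-3-yl]-2-methylidene-6-[(4,4,5,5-tetramethyl-1,3,2-dioxaborolan-2-yl)methyl]hept-5-enedioate | C=C[C@](C)(CC=O)[C@H](C(=C)C(=O)OC(C)(C)C)[C@@H](O[Si](C)(C)C(C)(C)C)/C=C(/CB1OC(C)(C)C(C)(C)O1)C(=O)OC | intermediate (not isolated)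
20 | tert-butyl 2-[(1R,2S,4S,5R,6R)-6-{[tert-butyl(dimethyl)silyl]oxy}-2-ethenyl-5-(3-methoxy-3-oxoprop-1-en-2-yl)-2-methyl-4-[(4,4,5,5-tetramethyl-1,3,2-dioxaborolan-2-yl)oxy]cyclohexyl]prop-2-enoate | C=C[C@]1(C)C[C@H](OB2OC(C)(C)C(C)(C)O2)[C@@H](C(=C)C(=O)OC)[C@H](O[Si](C)(C)C(C)(C)C)[C@H]1C(=C)C(=O)OC(C)(C)C | intermediate (not isolated)
21 | tert-butyl 2-[(1R,2S,4S,5R,6R)-6-{[tert-butyl(dimethyl)silyl]oxy}-2-ethenyl-4-hydroxy-5-(3-methoxy-3-oxoprop-1-en-2-yl)-2-methylcyclohexyl]prop-2-enoate | C=C[C@]1(C)C[C@H](O)[C@@H](C(=C)C(=O)OC)[C@H](O[Si](C)(C)C(C)(C)C)[C@H]1C(=C)C(=O)OC(C)(C)C | intermediate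
22 | angelic acid ((2Z)-2-methylbut-2-enoic acid) | C/C=C(/C)C(=O)O | starting material
23 | (2Z)-2-methylbut-2-enoic 2,4,6-trichlorobenzoic anhydride | C/C=C(/C)C(=O)OC(=O)c1c(Cl)cc(Cl)cc1Cl | intermediate (not isolated)
24 | tert-butyl 2-[(1R,2S,4S,5R,6R)-6-{[tert-butyl(dimethyl)silyl]oxy}-2-ethenyl-5-(3-methoxy-3-oxoprop-1-en-2-yl)-2-methyl-4-{[(2Z)-2-methylbut-2-enoyl]oxy}cyclohexyl]prop-2-enoate | C=C[C@]1(C)C[C@H](OC(=O)/C(C)=C\C)[C@@H](C(=C)C(=O)OC)[C@H](O[Si](C)(C)C(C)(C)C)[C@H]1C(=C)C(=O)OC(C)(C)C | intermediate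
25 | tert-butyl 2-[(1R,2S,4S,5S,6R)-2-ethenyl-6-hydroxy-5-(3-methoxy-3-oxoprop-1-en-2-yl)-2-methyl-4-{[(2Z)-2-methylbut-2-enoyl]oxy}cyclohexyl]prop-2-enoate | C=C[C@]1(C)C[C@H](OC(=O)/C(C)=C\C)[C@@H](C(=C)C(=O)OC)[C@H](O)[C@H]1C(=C)C(=O)OC(C)(C)C | intermediate (not isolated)
26 | tert-butyl 2-[(3aR,4S,6S,7R,7aR)-6-ethenyl-6-methyl-4-{[(2Z)-2-methylbut-2-enoyl]oxy}-3-methylidene-2-oxooctahydro-1-benzofuran-7-yl]prop-2-enoate | C=C[C@]1(C)C[C@H](OC(=O)/C(C)=C\C)[C@H]2C(=C)C(=O)O[C@@H]2[C@H]1C(=C)C(=O)OC(C)(C)C | intermediate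
27 | CNP0256928.3: 2-[(3aR,4S,6S,7R,7aR)-6-ethenyl-6-methyl-4-{[(2Z)-2-methylbut-2-enoyl]oxy}-3-methylidene-2-oxooctahydro-1-benzofuran-7-yl]prop-2-enoic acid | C=C[C@]1(C)C[C@H](OC(=O)/C(C)=C\C)[C@H]2C(=C)C(=O)O[C@@H]2[C@H]1C(=C)C(=O)O | target

Total step count: 13. Longest linear sequence: 13 steps (1 to 27); compounds 4, 12 and 22 enter as bought.

Steps most likely to fail

Step 10. The ester-deactivated boronate may add too slowly, and at the higher temperature then needed the O8 borate could close the C12 lactone or the boronate could undergo a 1,3-boron shift. The fallback closes the ring with chromium instead; it sets out from 15 and comes back at 21. Hydroalumination of 15 as in step 8, with formaldehyde as the electrophile, should give the (5Z)-6-(hydroxymethyl) enoate F1. CBr4/PPh3 would turn it into the allylic bromide F2, camphorsulfonic acid in methanol would free the primary alcohol F3, and Dess–Martin oxidation would give the bromo aldehyde F4. CrCl2 (divalent chromium) in THF at high dilution would then effect a Nozaki–Hiyama–Kishi allylation through the chair transition state of the trivalent allylchromium species; with C6 cis to the ester this should again give the trans C7/C8 relationship and, after aqueous work-up, 21.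

Step 8. Over-reduction (conjugate reduction of the tert-butyl acrylate or attack on an ester) or loss of olefin geometry through the allenolate before the alkenyl group reaches boron may occur. The fallback sets out from 15 and comes back at 17. Bu3SnH with Pd(PPh3)4 should add syn with tin α to the ester and give the α-stannyl enoate F5. Iodine would replace tin with retention to give the α-iodo enoate F6. Negishi coupling of F6 with IZnCH2Bpin and Pd(PPh3)4 would give 17.

Step 4. Enolisation by the boron reagent may give a mixture of enolate geometries, or the boron enolate may rearrange too slowly, eroding diastereo- and enantioselectivity. The fallback separates bond formation from absolute control; it sets out from 6 and comes back at 9. LiN(i-Pr)2 with Me3SiCl as internal quench in THF at −78 °C would give the trimethylsilyl ketene acetal F7, which on warming rearranges to the silyl ester F8. Hydrolysis gives the racemic acid F9. This would be resolved by fractional crystallisation of its 1-phenylethylammonium salt F10 (from the appropriate amine enantiomer, whichever carries 9), and acidification returns 9.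

Further compounds

F1 | step 10 | 1-tert-butyl 7-methyl (3R,4S,5Z)-4-{[tert-butyl(dimethyl)silyl]oxy}-3-[(3S)-5-{[tert-butyl(dimethyl)silyl]oxy}-3-methylpent-1-en-3-yl]-6-(hydroxymethyl)-2-methylidenehept-5-enedioate | C=C[C@](C)(CCO[Si](C)(C)C(C)(C)C)[C@H](C(=C)C(=O)OC(C)(C)C)[C@@H](O[Si](C)(C)C(C)(C)C)/C=C(/CO)C(=O)OC
F2 | step 10 | 1-tert-butyl 7-methyl (3R,4S,5E)-6-(bromomethyl)-4-{[tert-butyl(dimethyl)silyl]oxy}-3-[(3S)-5-{[tert-butyl(dimethyl)silyl]oxy}-3-methylpent-1-en-3-yl]-2-methylidenehept-5-enedioate | C=C[C@](C)(CCO[Si](C)(C)C(C)(C)C)[C@H](C(=C)C(=O)OC(C)(C)C)[C@@H](O[Si](C)(C)C(C)(C)C)/C=C(/CBr)C(=O)OC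
F3 | step 10 | 1-tert-butyl 7-methyl (3R,4S,5E)-6-(bromomethyl)-4-{[tert-butyl(dimethyl)silyl]oxy}-3-[(3S)-5-hydroxy-3-methylpent-1-en-3-yl]-2-methylidenehept-5-enedioate | C=C[C@](C)(CCO)[C@H](C(=C)C(=O)OC(C)(C)C)[C@@H](O[Si](C)(C)C(C)(C)C)/C=C(/CBr)C(=O)OC
F4 | step 10 | 1-tert-butyl 7-methyl (3R,4S,5E)-6-(bromomethyl)-4-{[tert-butyl(dimethyl)silyl]oxy}-3-[(3S)-3-methyl-5-oxopent-1-en-3-yl]-2-methylidenehept-5-enedioate | C=C[C@](C)(CC=O)[C@H](C(=C)C(=O)OC(C)(C)C)[C@@H](O[Si](C)(C)C(C)(C)C)/C=C(/CBr)C(=O)OC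
F5 | step 8 | 1-tert-butyl 7-methyl (3R,4R,5E)-4-{[tert-butyl(dimethyl)silyl]oxy}-3-[(3S)-5-{[tert-butyl(dimethyl)silyl]oxy}-3-methylpent-1-en-3-yl]-2-methylidene-6-(tributylstannyl)hept-5-enedioate | C=C[C@](C)(CCO[Si](C)(C)C(C)(C)C)[C@H](C(=C)C(=O)OC(C)(C)C)[C@@H](O[Si](C)(C)C(C)(C)C)/C=C(/[Sn](CCCC)(CCCC)CCCC)C(=O)OC
F6 | step 8 | 1-tert-butyl 7-methyl (3R,4R,5E)-4-{[tert-butyl(dimethyl)silyl]oxy}-3-[(3S)-5-{[tert-butyl(dimethyl)silyl]oxy}-3-methylpent-1-en-3-yl]-6-iodo-2-methylidenehept-5-enedioate | C=C[C@](C)(CCO[Si](C)(C)C(C)(C)C)[C@H](C(=C)C(=O)OC(C)(C)C)[C@@H](O[Si](C)(C)C(C)(C)C)/C=C(/I)C(=O)OC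
F7 | step 4 | tert-butyl (3E)-4-{[(2E)-5-{[tert-butyl(dimethyl)silyl]oxy}-3-methylpent-2-en-1-yl]oxy}-2-methylidene-4-[(trimethylsilyl)oxy]but-3-enoate | C=C(/C=C(\OC/C=C(\C)CCO[Si](C)(C)C(C)(C)C)O[Si](C)(C)C)C(=O)OC(C)(C)C
F8 | step 4 | trimethylsilyl rac-(2R,3S)-2-(3-tert-butoxy-3-oxoprop-1-en-2-yl)-3-(2-{[tert-butyl(dimethyl)silyl]oxy}ethyl)-3-methylpent-4-enoate (racemate, one enantiomer drawn) | C=C[C@](C)(CCO[Si](C)(C)C(C)(C)C)[C@H](C(=C)C(=O)OC(C)(C)C)C(=O)O[Si](C)(C)C
F9 | step 4 | rac-(2R,3S)-2-(3-tert-butoxy-3-oxoprop-1-en-2-yl)-3-(2-{[tert-butyl(dimethyl)silyl]oxy}ethyl)-3-methylpent-4-enoic acid (racemate of 9, one enantiomer drawn) | C=C[C@](C)(CCO[Si](C)(C)C(C)(C)C)[C@H](C(=C)C(=O)OC(C)(C)C)C(=O)O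
F10 | step 4 | 1-phenylethan-1-aminium (2R,3S)-2-(3-tert-butoxy-3-oxoprop-1-en-2-yl)-3-(2-{[tert-butyl(dimethyl)silyl]oxy}ethyl)-3-methylpent-4-enoate (amine stereochemistry not shown) | C=C[C@](C)(CCO[Si](C)(C)C(C)(C)C)[C@H](C(=C)C(=O)OC(C)(C)C)C(=O)[O-].CC([NH3+])c1ccccc1
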